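A direct plan would fix the diaryl ether first: SNAr of the symmetric phenol 4-methoxy-2,6-bis(methoxymethoxy)phenol A1 on 4-fluorobenzaldehyde A2 would give the ether aldehyde A3.
It would then erect both isoflavones on A3 one after the other: chalcone A4, oxidative 1,2-aryl shift and acid cyclisation to the mono-isoflavone A5, then acylation with an arylacetic acid, formylative ring closure to the 5-O-methyl ether A6 and a last O-demethylation.
Weak step 1, the oxidative aryl migration of chalcone A4: it would need a stoichiometric trivalent thallium oxidant on a substrate with three acid-labile acetals, and aldol, migration and cyclisation (three steps) would be spent on one pyranone ring.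
Weak step 2, the Friedel–Crafts acylation of the free polyphenol A5 and the ring closure after it: the second heterocycle would be built late, in a hot Lewis acid, on the most valuable intermediate, and the plan would stay linear (about eleven steps in one line).
Weak step 3, the closing demethylation of A6 with a boron trihalide: a methyl ether would be carried through the whole route only to be cut by a harsh Lewis acid on the finished, poorly soluble bis-isoflavone, after a lithiation–borylation–oxidation that only installs one oxygen of A1.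

**Retrosynthetic overview**
The target is read as a heterodimer of two isoflavone monomers, genistein and 8-chlorodaidzein. It is cut at the one bond that joins them: O–C8, between C-8 of ring A of the genistein half and the 4'-oxygen on ring B of the chlorinated half, the bond a phenol-coupling enzyme would presumably form.
Ring order: both pyranone rings exist before the ether. That of the chlorinated half is closed in a one-pot acylation/formylative cyclisation of 2-chlororesorcinol (chlorine fixed at C-8 by symmetry); that of the other half comes with commercial genistein.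
The key step is a copper-catalysed Ullmann C–O coupling of the C8-iodide 8 (iodine steered to C-8 by 5-O-alkylation) with phenol 5; it joins two C15 monomers to the full C30 skeleton, and one mild acid step then removes all four MOM groups.
The design needs no thallium-mediated rearrangement, no ring construction or acylation on the assembled core and no methyl ether to cleave; it is convergent, six steps, longest line four.

Key step: step 5

Remark: the target has no stereocentre and the diaryl ether rotates freely, so no stereocontrol is needed; genistein is taken as a commercial monomer.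

**Step 1**
Reactants: 1 2-chlororesorcinol (2-chlorobenzene-1,3-diol); 2 4-hydroxyphenylacetic acid
Product: 4 8-chloro-7-hydroxy-3-(4-hydroxyphenyl)-4H-chromen-4-one (8-chlorodaidzein), via deoxybenzoin 3 (not isolated)
Conditions: BF3·OEt2 (solvent), 90 °C; then DMF, MsCl, 50 → 80 °C; H2O
Reagents that add atoms: N,N-dimethylformamide, CN(C)C=O
Why: Friedel–Crafts (Nencki-type) C-acylation at C-4 of 2-chlororesorcinol, the only position ortho/para to both hydroxyls (C-4 and C-6 are equivalent), followed in the same pot by Vilsmeier-type C-formylation of the activated methylene and addition–elimination ring closure through the chelated ortho-hydroxyl, should give the isoflavone with chlorine necessarily at C-8.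

**Step 2**
Reactants: 4 8-chloro-7-hydroxy-3-(4-hydroxyphenyl)-4H-chromen-4-one
Product: 5 8-chloro-3-(4-hydroxyphenyl)-7-(methoxymethoxy)-4H-chromen-4-one
Conditions: K2CO3 (1.0 equiv), MOMCl (1.05 equiv), acetone, 0 °C → rt
Reagents that add atoms: chloromethyl methyl ether (MOMCl), COCCl
Why: Williamson O-alkylation should occur only at the 7-OH, a vinylogous carboxylic acid made still more acidic by the ortho chlorine and therefore the only hydroxyl deprotonated by one equivalent of carbonate, which leaves the 4'-OH free for the coupling.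

**Step 3**
Reactants: 6 genistein (5,7-dihydroxy-3-(4-hydroxyphenyl)-4H-chromen-4-one)
Product: 7 5,7-bis(methoxymethoxy)-3-[4-(methoxymethoxy)phenyl]-4H-chromen-4-one
Conditions: NaH (3.6 equiv), MOMCl (3.6 equiv), DMF, 0 °C → rt
Reagents that add atoms: chloromethyl methyl ether (MOMCl), COCCl
Why: Exhaustive Williamson O-alkylation with a strong base, needed to break the hydrogen bond of the 5-OH to the C-4 carbonyl, should give the tris-MOM ether, whose 5-O-alkyl group is also what directs the next step to C-8.

**Step 4**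
Reactants: 7 5,7-bis(methoxymethoxy)-3-[4-(methoxymethoxy)phenyl]-4H-chromen-4-one
Product: 8 8-iodo-5,7-bis(methoxymethoxy)-3-[4-(methoxymethoxy)phenyl]-4H-chromen-4-one
Conditions: NIS (1.1 equiv), DMF, rt → 40 °C, dark
Reagents that add atoms: N-iodosuccinimide (NIS), O=C1CCC(=O)N1I
Why: Electrophilic aromatic iodination under neutral conditions should go to C-8 of the phloroglucinol-type ring A, which in 5,7-di-O-alkylchromones is para to the 5-alkoxy group and flanked only by the 7-OMOM group and the ring oxygen, whereas C-6 is buried between two OMOM groups and ring B carries a single donor; succinimide is the only by-product, so the acetals survive.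

**Step 5**
Reactants: 8 8-iodo-5,7-bis(methoxymethoxy)-3-[4-(methoxymethoxy)phenyl]-4H-chromen-4-one; 5 8-chloro-3-(4-hydroxyphenyl)-7-(methoxymethoxy)-4H-chromen-4-one
Product: 9 8-{4-[8-chloro-7-(methoxymethoxy)-4-oxo-4H-chromen-3-yl]phenoxy}-5,7-bis(methoxymethoxy)-3-[4-(methoxymethoxy)phenyl]-4H-chromen-4-one
Conditions: CuI (20 mol%), picolinic acid (40 mol%), K3PO4 (2 equiv), dry DMSO, 4 Å molecular sieves, 90 °C, Ar
Reagents that add atoms: none
Why: Ullmann-type C–O cross-coupling: K3PO4 forms the 4'-phenoxide of 5, which binds picolinate-ligated monovalent copper; oxidative addition of the C8–I bond of 8 and C–O reductive elimination from the trivalent copper intermediate forge the O–C8 diaryl ether bond and with it the complete C30 skeleton from two C15 monomers. The closest known reaction type is the CuI/picolinic acid coupling of ortho-substituted aryl iodides with phenols to hindered diaryl ethers. No ring is closed and no stereocentre is formed, since both pyranone rings are already present and the ether axis rotates freely. The step needs chemoselectivity for C–I over the C8–Cl bond of 5, which copper does not activate at 90 °C, and arylation at a single oxygen, secured because the 4'-OH is the only free hydroxyl while all others are base-stable MOM ethers. The two ortho oxygens of 8 (O-1 and the 7-OMOM group) are small and can pre-coordinate copper, which should offset the steric demand of the doubly flanked iodide. Dry phosphate in DMSO keeps hydroxide out, so the base-sensitive C-2 positions of both chromones should not be attacked.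

**Step 6**
Reactants: 9 the tetrakis-MOM ether of the target
Product: 10 bisoflavolin H (8-[4-(8-chloro-7-hydroxy-4-oxo-4H-chromen-3-yl)phenoxy]-5,7-dihydroxy-3-(4-hydroxyphenyl)-4H-chromen-4-one)
Conditions: 3 M aq HCl, MeOH/THF, 50 °C
Reagents that add atoms: none
Why: Acid-catalysed acetal exchange with methanol should remove all four MOM groups as dimethoxymethane, while the diaryl ether, the aryl chloride and both chromones are inert to dilute acid at 50 °C, far below the forcing conditions of a Wessely–Moser isomerisation.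

**Compound list**
1 | 2-chlororesorcinol (2-chlorobenzene-1,3-diol) | Oc1cccc(O)c1Cl | starting material
2 | 4-hydroxyphenylacetic acid | OC(=O)Cc1ccc(O)cc1 | starting material
3 | 1-(3-chloro-2,4-dihydroxyphenyl)-2-(4-hydroxyphenyl)ethan-1-one (deoxybenzoin, not isolated) | O=C(Cc1ccc(O)cc1)c1ccc(O)c(Cl)c1O | intermediate
4 | 8-chloro-7-hydroxy-3-(4-hydroxyphenyl)-4H-chromen-4-one (8-chlorodaidzein) | O=c1c(-c2ccc(O)cc2)coc2c(Cl)c(O)ccc12 | intermediate
5 | 8-chloro-3-(4-hydroxyphenyl)-7-(methoxymethoxy)-4H-chromen-4-one | O=c1c(-c2ccc(O)cc2)coc2c(Cl)c(OCOC)ccc12 | intermediate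
6 | genistein, 5,7-dihydroxy-3-(4-hydroxyphenyl)-4H-chromen-4-one | O=c1c(-c2ccc(O)cc2)coc2cc(O)cc(O)c12 | starting material
7 | 5,7-bis(methoxymethoxy)-3-[4-(methoxymethoxy)phenyl]-4H-chromen-4-one | O=c1c(-c2ccc(OCOC)cc2)coc2cc(OCOC)cc(OCOC)c12 | intermediate
8 | 8-iodo-5,7-bis(methoxymethoxy)-3-[4-(methoxymethoxy)phenyl]-4H-chromen-4-one | O=c1c(-c2ccc(OCOC)cc2)coc2c(I)c(OCOC)cc(OCOC)c12 | intermediate
9 | 8-{4-[8-chloro-7-(methoxymethoxy)-4-oxo-4H-chromen-3-yl]phenoxy}-5,7-bis(methoxymethoxy)-3-[4-(methoxymethoxy)phenyl]-4H-chromen-4-one | O=c1c(-c2ccc(Oc3c(OCOC)cc(OCOC)c4c(=O)c(-c5ccc(OCOC)cc5)coc34)cc2)coc2c(Cl)c(OCOC)ccc12 | intermediate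
10 | bisoflavolin H, 8-[4-(8-chloro-7-hydroxy-4-oxo-4H-chromen-3-yl)phenoxy]-5,7-dihydroxy-3-(4-hydroxyphenyl)-4H-chromen-4-one | O=c1c(-c2ccc(Oc3c(O)cc(O)c4c(=O)c(-c5ccc(O)cc5)coc34)cc2)coc2c(Cl)c(O)ccc12 | target

**Count and risks**
Total steps: 6. Longest linear sequence: 4 (steps 1, 2, 5, 6 or steps 3, 4, 5, 6).

Steps most likely to fail:

1. Step 5 (key coupling). Copper may add too slowly into the electron-rich, doubly ortho-oxygenated C8–I bond, so that reductive loss of iodine or base-induced opening of a pyranone ring takes over. Fallback: invert the polarity of the union, so that the hindered partner is the nucleophile and the iodide is unhindered. The fallback sets out from 8 and from 1 and comes back at 9.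
   - Miyaura borylation of 8 (Pd(dppf)Cl2, bis(pinacolato)diboron, KOAc, dioxane, 80 °C) would give 5,7-bis(methoxymethoxy)-3-[4-(methoxymethoxy)phenyl]-8-(4,4,5,5-tetramethyl-1,3,2-dioxaborolan-2-yl)-4H-chromen-4-one F1.
   - Oxidation with NaBO3·4H2O in THF/H2O would give 8-hydroxy-5,7-bis(methoxymethoxy)-3-[4-(methoxymethoxy)phenyl]-4H-chromen-4-one F2.
   - In parallel, 1 and 4-iodophenylacetic acid F3 would be taken through the conditions of step 1, via 1-(3-chloro-2,4-dihydroxyphenyl)-2-(4-iodophenyl)ethan-1-one F4, to 8-chloro-7-hydroxy-3-(4-iodophenyl)-4H-chromen-4-one F5.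
   - Protection as in step 2 would give 8-chloro-3-(4-iodophenyl)-7-(methoxymethoxy)-4H-chromen-4-one F6.
   - Ullmann coupling of the electron-rich phenol F2 with the unhindered aryl iodide F6 (CuI, picolinic acid, K3PO4, DMSO, 90 °C) should then give 9.

2. Step 4 (iodination). Regiocontrol may be lost through attack at C-6 or double iodination, or traces of acid may remove the 5-O-MOM group, after which the freed hydroxyl would steer iodine to C-6. Fallback: place the iodine before the pyranone ring exists, so that ring closure defines its position. The fallback sets out from 2 and comes back at 8.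
   - Acylation of phloroglucinol F7 with 2 in BF3·OEt2 would give 2-(4-hydroxyphenyl)-1-(2,4,6-trihydroxyphenyl)ethan-1-one F8.
   - K2CO3/MOMCl in acetone would protect all but one chelated ortho-hydroxyl, to give 1-[2-hydroxy-4,6-bis(methoxymethoxy)phenyl]-2-[4-(methoxymethoxy)phenyl]ethan-1-one F9.
   - NIS in DMF would iodinate ortho to the free hydroxyl, to give 1-[2-hydroxy-3-iodo-4,6-bis(methoxymethoxy)phenyl]-2-[4-(methoxymethoxy)phenyl]ethan-1-one F10.
   - Ring closure through that same hydroxyl with Me2NCH(OMe)2 in toluene at 90 °C must turn the iodinated carbon into C-8 and should give 8.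

3. Step 2 (mono-protection). Both hydroxyls may be alkylated, or the wrong oxygen, to give mixtures that are hard to separate. Fallback: install the MOM group before ring B is present and form the C3–aryl bond by cross-coupling. The fallback sets out from 1 and comes back at 5.
   - Acetylation of 1 (AcOH, BF3·OEt2, 90 °C) would give 1-(3-chloro-2,4-dihydroxyphenyl)ethan-1-one F11.
   - K2CO3/MOMCl would alkylate only the non-chelated hydroxyl, to give 1-[3-chloro-2-hydroxy-4-(methoxymethoxy)phenyl]ethan-1-one F12.
   - Me2NCH(OMe)2 at 90 °C would give (E)-1-[3-chloro-2-hydroxy-4-(methoxymethoxy)phenyl]-3-(dimethylamino)prop-2-en-1-one F13.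
   - Iodine in CHCl3 would cyclise it to 8-chloro-3-iodo-7-(methoxymethoxy)-4H-chromen-4-one F14.
   - Suzuki–Miyaura coupling with 4-hydroxyphenylboronic acid F15 (Pd(PPh3)4, aq Na2CO3, DME, 80 °C; the C–I bond reacts, the C–Cl bond does not) should give 5.

**Further compounds**
F1 | step 5 | 5,7-bis(methoxymethoxy)-3-[4-(methoxymethoxy)phenyl]-8-(4,4,5,5-tetramethyl-1,3,2-dioxaborolan-2-yl)-4H-chromen-4-one | O=c1c(-c2ccc(OCOC)cc2)coc2c(B3OC(C)(C)C(C)(C)O3)c(OCOC)cc(OCOC)c12
F2 | step 5 | 8-hydroxy-5,7-bis(methoxymethoxy)-3-[4-(methoxymethoxy)phenyl]-4H-chromen-4-one | O=c1c(-c2ccc(OCOC)cc2)coc2c(O)c(OCOC)cc(OCOC)c12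
F3 | step 5 | 4-iodophenylacetic acid | OC(=O)Cc1ccc(I)cc1
F4 | step 5 | 1-(3-chloro-2,4-dihydroxyphenyl)-2-(4-iodophenyl)ethan-1-one | O=C(Cc1ccc(I)cc1)c1ccc(O)c(Cl)c1O
F5 | step 5 | 8-chloro-7-hydroxy-3-(4-iodophenyl)-4H-chromen-4-one | O=c1c(-c2ccc(I)cc2)coc2c(Cl)c(O)ccc12
F6 | step 5 | 8-chloro-3-(4-iodophenyl)-7-(methoxymethoxy)-4H-chromen-4-one | O=c1c(-c2ccc(I)cc2)coc2c(Cl)c(OCOC)ccc12
F7 | step 4 | phloroglucinol (benzene-1,3,5-triol) | Oc1cc(O)cc(O)c1
F8 | step 4 | 2-(4-hydroxyphenyl)-1-(2,4,6-trihydroxyphenyl)ethan-1-one | O=C(Cc1ccc(O)cc1)c1c(O)cc(O)cc1O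
F9 | step 4 | 1-[2-hydroxy-4,6-bis(methoxymethoxy)phenyl]-2-[4-(methoxymethoxy)phenyl]ethan-1-one | COCOc1ccc(CC(=O)c2c(O)cc(OCOC)cc2OCOC)cc1
F10 | step 4 | 1-[2-hydroxy-3-iodo-4,6-bis(methoxymethoxy)phenyl]-2-[4-(methoxymethoxy)phenyl]ethan-1-one | COCOc1ccc(CC(=O)c2c(O)c(I)c(OCOC)cc2OCOC)cc1
F11 | step 2 | 1-(3-chloro-2,4-dihydroxyphenyl)ethan-1-one | CC(=O)c1ccc(O)c(Cl)c1O
F12 | step 2 | 1-[3-chloro-2-hydroxy-4-(methoxymethoxy)phenyl]ethan-1-one | CC(=O)c1ccc(OCOC)c(Cl)c1O
F13 | step 2 | (E)-1-[3-chloro-2-hydroxy-4-(methoxymethoxy)phenyl]-3-(dimethylamino)prop-2-en-1-one | CN(C)/C=C/C(=O)c1ccc(OCOC)c(Cl)c1O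
F14 | step 2 | 8-chloro-3-iodo-7-(methoxymethoxy)-4H-chromen-4-one | O=c1c(I)coc2c(Cl)c(OCOC)ccc12
F15 | step 2 | 4-hydroxyphenylboronic acid | OB(O)c1ccc(O)cc1
A1 | direct plan | 4-methoxy-2,6-bis(methoxymethoxy)phenol | Oc1c(OCOC)cc(OC)cc1OCOC
A2 | direct plan | 4-fluorobenzaldehyde | O=Cc1ccc(F)cc1
A3 | direct plan | 4-[4-methoxy-2,6-bis(methoxymethoxy)phenoxy]benzaldehyde | O=Cc1ccc(Oc2c(OCOC)cc(OC)cc2OCOC)cc1
A4 | direct plan | (E)-1-[3-chloro-2-hydroxy-4-(methoxymethoxy)phenyl]-3-{4-[4-methoxy-2,6-bis(methoxymethoxy)phenoxy]phenyl}prop-2-en-1-one | COCOc1ccc(C(=O)/C=C/c2ccc(Oc3c(OCOC)cc(OC)cc3OCOC)cc2)c(O)c1Cl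
A5 | direct plan | 8-chloro-3-[4-(2,6-dihydroxy-4-methoxyphenoxy)phenyl]-7-hydroxy-4H-chromen-4-one | O=c1c(-c2ccc(Oc3c(O)cc(OC)cc3O)cc2)coc2c(Cl)c(O)ccc12
A6 | direct plan | 8-[4-(8-chloro-7-hydroxy-4-oxo-4H-chromen-3-yl)phenoxy]-7-hydroxy-3-(4-hydroxyphenyl)-5-methoxy-4H-chromen-4-one | O=c1c(-c2ccc(Oc3c(O)cc(OC)c4c(=O)c(-c5ccc(O)cc5)coc34)cc2)coc2c(Cl)c(O)ccc12
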